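**Retrosynthetic overview**
1. Target 25 comes from 24 by removing the O-methyl and tert-butyl groups. Compound 24 comes from bicyclic ketone 21 by C7 reduction, acetylation and oxidation of the doubly allylic C3 methylene.
2. Rings A and B form together in one flask. A propargyl Claisen rearrangement (C5–C6) releases a 1,1-disubstituted allene. Its methyl-bearing π bond (C5=C4) then adds to a 2-methoxydiene (C10=C1–C2=C3), giving the angular C19 methyl and the C4 exocyclic methylene directly.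
3. Both enol ethers come from one double methylenation of diester 18, which supplies C3 and C6.
4. C8 and the quaternary C9 come from an Ireland–Claisen rearrangement with chirality transfer from the lipase-resolved (S)-allylic propionate 10.
5. C13 and the side chain come from (R)-citronellic acid. The E C9=C10 alkene comes from Negishi carboalumination.

Assumption: atom labels C1–C20 follow clerodane numbering (C5/C10 ring fusion, C9 quaternary carbon with the side chain, C18 exocyclic methylene, C19 methyl on C5, C20 methyl on C9, C17 methyl on C8).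

**Step 1**
Reactants: 1 (R)-citronellic acid
Product: 2 tert-butyl (3R)-3,7-dimethyloct-6-enoate
Conditions: Boc2O (1.5 equiv), DMAP (0.2 equiv), t-BuOH, 30 °C
Reagents that add atoms: di-tert-butyl dicarbonate CC(C)(C)OC(=O)OC(=O)OC(C)(C)C
Why: DMAP-catalysed mixed-anhydride esterification (Takeda tert-butyl ester synthesis) masks the acid as an ester that resists the later enolate, lipase and titanium steps and leaves C13 untouched.

**Step 2**
Reactants: 2 tert-butyl (3R)-3,7-dimethyloct-6-enoate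
Product: 3 tert-butyl (3R)-3-methyl-6-oxohexanoate
Conditions: O3, CH2Cl2, −78 °C; Me2S, −78 → 23 °C
Reagents that add atoms: ozone [O-][O+]=O
Why: Ozonolysis with reductive work-up (Criegee mechanism) cleaves the only alkene to the aldehyde whose carbonyl carbon becomes C9.

**Step 3**
Reactants: 3 tert-butyl (3R)-3-methyl-6-oxohexanoate
Product: 4 tert-butyl (3R)-3-methylhept-6-ynoate
Conditions: MeC(O)C(N2)P(O)(OMe)2, K2CO3, MeOH, 0 → 23 °C
Reagents that add atoms: dimethyl (1-diazo-2-oxopropyl)phosphonate COP(=O)(OC)C(=[N+]=[N-])C(C)=O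
Why: Seyferth–Gilbert homologation in the Ohira–Bestmann version gives the terminal alkyne (new carbon = C10) under carbonate conditions that touch neither C13 nor the tert-butyl ester.

**Step 4**
Reactants: 4 tert-butyl (3R)-3-methylhept-6-ynoate; 5 acetaldehyde; 6 propionic anhydride
Product: 9 tert-butyl (3R,6E,8RS)-3,6-dimethyl-8-(propanoyloxy)non-6-enoate, via alkenylalane 7 (not isolated), via aluminium alkoxide 8 (not isolated)
Conditions: Me3Al, Cp2ZrCl2 (20 mol %), CH2Cl2, 0 → 23 °C; MeCHO, −78 → 0 °C; (EtCO)2O, DMAP, 0 → 23 °C; then H2O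
Reagents that add atoms: trimethylaluminium C[Al](C)C; acetaldehyde CC=O; propionic anhydride CCC(=O)OC(=O)CC
Why: Negishi zirconium-catalysed methylalumination adds Me and Al syn with Me on the internal carbon, which fixes the E C9=C10 alkene (C20 methyl), and 1,2-addition of the alkenylalane to acetaldehyde followed by acylation in the flask gives the propionate as a 1:1 mixture at the carbinol carbon.

**Step 5**
Reactants: 9 tert-butyl (3R,6E,8RS)-3,6-dimethyl-8-(propanoyloxy)non-6-enoate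
Product: 10 tert-butyl (3R,6E,8S)-3,6-dimethyl-8-(propanoyloxy)non-6-enoate
Conditions: CAL-B (immobilised), n-BuOH (3 equiv), MTBE, 30 °C, stopped at about 52% conversion
Reagents that add atoms: none
Why: Lipase kinetic resolution (Kazlauskas rule: CAL-B cleaves the R ester of a methyl alkenyl carbinol) removes the 8R diastereomer as its alcohol and leaves the 8S propionate in high diastereomeric purity, at the price of a 50% ceiling on yield.

**Step 6**
Reactants: 10 tert-butyl (3R,6E,8S)-3,6-dimethyl-8-(propanoyloxy)non-6-enoate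
Product: 13 (2S,3R,6R)-8-tert-butoxy-2,3,6-trimethyl-8-oxo-3-[(E)-prop-1-enyl]octanoic acid, via silyl ketene acetal 11 (not isolated), via silyl ester 12 (not isolated)
Conditions: LiN(iPr)2 (2.3 equiv), THF–DMPU 4:1, −78 °C; TBSCl; −78 → 50 °C; 1 M HCl, THF, 23 °C
Reagents that add atoms: none
Why: Ireland–Claisen rearrangement of the Z silyl ketene acetal goes through a chair transition state with the carbinol methyl, the C17 methyl and the side chain equatorial, so the S carbinol centre is transferred to the quaternary C9 (R) and to C8 (S) and the new alkene is E.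

**Step 7**
Reactants: 13 (2S,3R,6R)-8-tert-butoxy-2,3,6-trimethyl-8-oxo-3-[(E)-prop-1-enyl]octanoic acid; 14 but-2-yn-1-ol
Product: 15 1-(but-2-yn-1-yl) 8-tert-butyl (2S,3R,6R)-2,3,6-trimethyl-3-[(E)-prop-1-enyl]octanedioate
Conditions: EDC·HCl, DMAP, CH2Cl2, 0 → 23 °C
Reagents that add atoms: but-2-yn-1-ol CC#CCO
Why: Steglich esterification attaches the four carbons that become C18, C4, C5 and C19 without epimerising C8.

**Step 8**
Reactants: 15 1-(but-2-yn-1-yl) 8-tert-butyl (2S,3R,6R)-2,3,6-trimethyl-3-[(E)-prop-1-enyl]octanedioate; 16 methyl (triphenylphosphoranylidene)acetate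
Product: 18 1-(but-2-yn-1-yl) 8-tert-butyl (2S,3R,6R)-3-[(E)-3-methoxy-3-oxoprop-1-enyl]-2,3,6-trimethyloctanedioate, via aldehyde 17 (not isolated)
Conditions: O3, CH2Cl2, −78 °C (indicator end point); PPh3; then 16, −78 → 40 °C
Reagents that add atoms: methyl (triphenylphosphoranylidene)acetate COC(=O)C=P(c1ccccc1)(c1ccccc1)c1ccccc1
Why: Ozonolysis of the alkene (far faster than attack on the alkyne) followed in the same flask by Wittig olefination of the non-enolisable neopentyl aldehyde by the stabilised ylide gives the E enoate (new carbons C1 and C2).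

**Step 9**
Reactants: 18 1-(but-2-yn-1-yl) 8-tert-butyl (2S,3R,6R)-3-[(E)-3-methoxy-3-oxoprop-1-enyl]-2,3,6-trimethyloctanedioate
Product: 19 tert-butyl (3R,6R,7S)-8-(but-2-yn-1-yloxy)-6-[(1E)-3-methoxybuta-1,3-dienyl]-3,6,7-trimethylnon-8-enoate
Conditions: Cp2TiMe2 (5 equiv), toluene, 60 °C, dark
Reagents that add atoms: dimethyltitanocene C[Ti](C)(C1C=CC=C1)C1C=CC=C1
Why: Petasis methylenation (Cp2Ti=CH2 formed by loss of methane) turns the two unhindered ester carbonyls into the 2-methoxydiene (C3) and the propargyl vinyl ether (C6), while the bulky tert-butyl ester reacts far more slowly, the oxophilic carbene prefers C=O to the dialkyl alkyne, and 60 °C is below the onset of the Claisen step.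

**Step 10**
Reactants: 19 tert-butyl (3R,6R,7S)-8-(but-2-yn-1-yloxy)-6-[(1E)-3-methoxybuta-1,3-dienyl]-3,6,7-trimethylnon-8-enoate
Product: 21 tert-butyl (3R)-5-[(1R,2S,4aS,8aR)-7-methoxy-1,2,4a-trimethyl-5-methylidene-3-oxo-1,2,3,4,4a,5,6,8a-octahydronaphthalen-1-yl]-3-methylpentanoate, via allenyl ketone 20 (not isolated)
Conditions: toluene (5 mM), BHT, 120 °C; then [RhCl(cod)]2 (5 mol %), P(O-2-PhC6H4)3 (12 mol %), 100 °C, same flask
Reagents that add atoms: none
Why: Proposed new method: a Saucy–Marbet-type propargyl Claisen rearrangement forms C5–C6 and unmasks allene 20, whose methyl-bearing proximal π bond then enters an intramolecular [4+2] cycloaddition with the 2-methoxydiene on monovalent rhodium (oxidative cyclisation to a rhodacycle, then reductive elimination; closest known reaction type: rhodium-catalysed diene–allene [4+2] cycloaddition that places an angular methyl next to an exocyclic methylene), so both rings, C5 and C10 are set at once through a chair-like tether in which C17 and the side chain are equatorial and the slim sp carbon C4, not the C19 methyl, sits syn-axial to C20, which gives the cis-fused 4aS,8aR product.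

**Step 11**
Reactants: 21 tert-butyl (3R)-5-[(1R,2S,4aS,8aR)-7-methoxy-1,2,4a-trimethyl-5-methylidene-3-oxo-1,2,3,4,4a,5,6,8a-octahydronaphthalen-1-yl]-3-methylpentanoate
Product: 22 tert-butyl (3R)-5-[(1R,2S,3S,4aS,8aR)-3-hydroxy-7-methoxy-1,2,4a-trimethyl-5-methylidene-1,2,3,4,4a,5,6,8a-octahydronaphthalen-1-yl]-3-methylpentanoate
Conditions: SmI2 (2.5 equiv), H2O (50 equiv), THF, 0 °C
Reagents that add atoms: none
Why: Single-electron ketyl reduction by divalent samarium gives the thermodynamically preferred equatorial C7 alcohol (S), whereas hydride reagents would be pushed by the syn-axial C20 and C4 groups to the axial epimer.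

**Step 12**
Reactants: 22 tert-butyl (3R)-5-[(1R,2S,3S,4aS,8aR)-3-hydroxy-7-methoxy-1,2,4a-trimethyl-5-methylidene-1,2,3,4,4a,5,6,8a-octahydronaphthalen-1-yl]-3-methylpentanoate
Product: 23 tert-butyl (3R)-5-[(1R,2S,3S,4aS,8aR)-3-acetyloxy-7-methoxy-1,2,4a-trimethyl-5-methylidene-1,2,3,4,4a,5,6,8a-octahydronaphthalen-1-yl]-3-methylpentanoate
Conditions: Ac2O, DMAP, pyridine, 23 °C
Reagents that add atoms: acetic anhydride CC(=O)OC(C)=O
Why: DMAP-catalysed acetylation of the equatorial alcohol proceeds with retention, and the basic medium preserves the enol ether.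

**Step 13**
Reactants: 23 tert-butyl (3R)-5-[(1R,2S,3S,4aS,8aR)-3-acetyloxy-7-methoxy-1,2,4a-trimethyl-5-methylidene-1,2,3,4,4a,5,6,8a-octahydronaphthalen-1-yl]-3-methylpentanoate
Product: 24 tert-butyl (3R)-5-[(1R,2S,3S,4aS,8aR)-3-acetyloxy-7-methoxy-1,2,4a-trimethyl-5-methylidene-6-oxo-1,2,3,4,4a,5,6,8a-octahydronaphthalen-1-yl]-3-methylpentanoate
Conditions: Rh2(cap)4 (1 mol %), t-BuOOH, K2CO3, CH2Cl2, 23 °C
Reagents that add atoms: tert-butyl hydroperoxide CC(C)(C)OO
Why: Dirhodium caprolactamate-catalysed allylic oxidation with tert-butyl hydroperoxide (Doyle oxidation) attacks the weakest C–H bonds, the doubly allylic C3 methylene between the enol ether and the exocyclic alkene, and gives the cross-conjugated ketone.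

**Step 14**
Reactants: 24 tert-butyl (3R)-5-[(1R,2S,3S,4aS,8aR)-3-acetyloxy-7-methoxy-1,2,4a-trimethyl-5-methylidene-6-oxo-1,2,3,4,4a,5,6,8a-octahydronaphthalen-1-yl]-3-methylpentanoate
Product: 25 (3R)-5-[(1R,2S,3S,4aS,8aR)-3-acetyloxy-7-hydroxy-1,2,4a-trimethyl-5-methylidene-6-oxo-1,2,3,4,4a,5,6,8a-octahydronaphthalen-1-yl]-3-methylpentanoic acid
Conditions: BCl3 (3 equiv), CH2Cl2, −78 → −10 °C; then H2O
Reagents that add atoms: none
Why: Chelation-assisted Lewis acid dealkylation, in which BCl3 binds the C3 carbonyl and the neighbouring methoxy oxygen so that chloride removes the methyl group and the tert-butyl ester ionises at the same time, frees the diosphenol and the acid while the secondary acetate survives below 0 °C.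

**Compound list**
1 | (R)-citronellic acid | CC(C)=CCC[C@@H](C)CC(=O)O | starting material
2 | tert-butyl (3R)-3,7-dimethyloct-6-enoate | CC(C)=CCC[C@@H](C)CC(=O)OC(C)(C)C | intermediate
3 | tert-butyl (3R)-3-methyl-6-oxohexanoate | O=CCC[C@@H](C)CC(=O)OC(C)(C)C | intermediate
4 | tert-butyl (3R)-3-methylhept-6-ynoate | C#CCC[C@@H](C)CC(=O)OC(C)(C)C | intermediate
5 | acetaldehyde | CC=O | starting material
6 | propionic anhydride | CCC(=O)OC(=O)CC | starting material
7 | (E)-alkenyl(dimethyl)alane from 4 (Al on C10, cis to the new C20 methyl) | C[Al](C)/C=C(\C)CC[C@@H](C)CC(=O)OC(C)(C)C | intermediate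
8 | dimethylaluminium alkoxide of the allylic alcohol (both carbinol epimers) | C[Al](C)OC(C)/C=C(\C)CC[C@@H](C)CC(=O)OC(C)(C)C | intermediate
9 | tert-butyl (3R,6E,8RS)-3,6-dimethyl-8-(propanoyloxy)non-6-enoate | CCC(=O)OC(C)/C=C(\C)CC[C@@H](C)CC(=O)OC(C)(C)C | intermediate
10 | tert-butyl (3R,6E,8S)-3,6-dimethyl-8-(propanoyloxy)non-6-enoate | CCC(=O)O[C@@H](C)/C=C(\C)CC[C@@H](C)CC(=O)OC(C)(C)C | intermediate
11 | (Z)-O-tert-butyldimethylsilyl ketene acetal of 10 | C/C=C(\O[Si](C)(C)C(C)(C)C)O[C@@H](C)/C=C(\C)CC[C@@H](C)CC(=O)OC(C)(C)C | intermediate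
12 | tert-butyldimethylsilyl ester of 13 | C/C=C/[C@@](C)(CC[C@@H](C)CC(=O)OC(C)(C)C)[C@H](C)C(=O)O[Si](C)(C)C(C)(C)C | intermediate
13 | (2S,3R,6R)-8-tert-butoxy-2,3,6-trimethyl-8-oxo-3-[(E)-prop-1-enyl]octanoic acid | C/C=C/[C@@](C)(CC[C@@H](C)CC(=O)OC(C)(C)C)[C@H](C)C(=O)O | intermediate
14 | but-2-yn-1-ol | CC#CCO | starting material
15 | 1-(but-2-yn-1-yl) 8-tert-butyl (2S,3R,6R)-2,3,6-trimethyl-3-[(E)-prop-1-enyl]octanedioate | C/C=C/[C@@](C)(CC[C@@H](C)CC(=O)OC(C)(C)C)[C@H](C)C(=O)OCC#CC | intermediate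
16 | methyl (triphenylphosphoranylidene)acetate | COC(=O)C=P(c1ccccc1)(c1ccccc1)c1ccccc1 | starting material
17 | 1-(but-2-yn-1-yl) 8-tert-butyl (2S,3S,6R)-3-formyl-2,3,6-trimethyloctanedioate | O=C[C@@](C)(CC[C@@H](C)CC(=O)OC(C)(C)C)[C@H](C)C(=O)OCC#CC | intermediate
18 | 1-(but-2-yn-1-yl) 8-tert-butyl (2S,3R,6R)-3-[(E)-3-methoxy-3-oxoprop-1-enyl]-2,3,6-trimethyloctanedioate | COC(=O)/C=C/[C@@](C)(CC[C@@H](C)CC(=O)OC(C)(C)C)[C@H](C)C(=O)OCC#CC | intermediate
19 | tert-butyl (3R,6R,7S)-8-(but-2-yn-1-yloxy)-6-[(1E)-3-methoxybuta-1,3-dienyl]-3,6,7-trimethylnon-8-enoate | C=C(OC)/C=C/[C@@](C)(CC[C@@H](C)CC(=O)OC(C)(C)C)[C@H](C)C(=C)OCC#CC | intermediate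
20 | tert-butyl (3R,6R,7S)-6-[(1E)-3-methoxybuta-1,3-dienyl]-3,6,7,10-tetramethyl-8-oxododeca-10,11-dienoate | C=C(OC)/C=C/[C@@](C)(CC[C@@H](C)CC(=O)OC(C)(C)C)[C@H](C)C(=O)CC(C)=C=C | intermediate
21 | tert-butyl (3R)-5-[(1R,2S,4aS,8aR)-7-methoxy-1,2,4a-trimethyl-5-methylidene-3-oxo-1,2,3,4,4a,5,6,8a-octahydronaphthalen-1-yl]-3-methylpentanoate | C=C1CC(OC)=C[C@@H]2[C@@](C)(CC[C@@H](C)CC(=O)OC(C)(C)C)[C@H](C)C(=O)C[C@]12C | intermediate
22 | tert-butyl (3R)-5-[(1R,2S,3S,4aS,8aR)-3-hydroxy-7-methoxy-1,2,4a-trimethyl-5-methylidene-1,2,3,4,4a,5,6,8a-octahydronaphthalen-1-yl]-3-methylpentanoate | C=C1CC(OC)=C[C@@H]2[C@@](C)(CC[C@@H](C)CC(=O)OC(C)(C)C)[C@H](C)[C@@H](O)C[C@]12C | intermediate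
23 | tert-butyl (3R)-5-[(1R,2S,3S,4aS,8aR)-3-acetyloxy-7-methoxy-1,2,4a-trimethyl-5-methylidene-1,2,3,4,4a,5,6,8a-octahydronaphthalen-1-yl]-3-methylpentanoate | C=C1CC(OC)=C[C@@H]2[C@@](C)(CC[C@@H](C)CC(=O)OC(C)(C)C)[C@H](C)[C@@H](OC(C)=O)C[C@]12C | intermediate
24 | tert-butyl (3R)-5-[(1R,2S,3S,4aS,8aR)-3-acetyloxy-7-methoxy-1,2,4a-trimethyl-5-methylidene-6-oxo-1,2,3,4,4a,5,6,8a-octahydronaphthalen-1-yl]-3-methylpentanoate | C=C1C(=O)C(OC)=C[C@@H]2[C@@](C)(CC[C@@H](C)CC(=O)OC(C)(C)C)[C@H](C)[C@@H](OC(C)=O)C[C@]12C | intermediate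
25 | (3R)-5-[(1R,2S,3S,4aS,8aR)-3-acetyloxy-7-hydroxy-1,2,4a-trimethyl-5-methylidene-6-oxo-1,2,3,4,4a,5,6,8a-octahydronaphthalen-1-yl]-3-methylpentanoic acid (CNP0257844.1) | C=C1C(=O)C(O)=C[C@@H]2[C@@](C)(CC[C@@H](C)CC(=O)O)[C@H](C)[C@@H](OC(C)=O)C[C@]12C | target

**Total step count:** 14. **Longest linear sequence:** 14 (fully linear; 5, 6, 14 and 16 are bought).

**Three steps most likely to fail**

*Step 10 (Claisen/[4+2] in one flask).* The keto tether is enolisable, and an alkoxydiene has not been tested in this cycloaddition. The fallback sets out from 19. The Claisen step is run alone with [(Ph3PAu)3O]BF4 at 23 °C, and 20 is isolated. The ketone is then reduced under reagent control with (R)-Me-CBS and catecholborane at −78 °C, overriding the Felkin preference, to give allenyl alcohol F1. Acetylation gives allenyl acetate F2. The ring-forming step is now carried out on a redesigned substrate that has an sp3 C7 with an equatorial acetate and no enolisable ketone. It is run either on zerovalent nickel (Ni(cod)2 with the same phosphite) or purely thermally at 180 °C. The cycloadduct is 23, where the route is rejoined, so steps 11 and 12 fall away.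

*Step 9 (double methylenation beside an alkyne).* Cp2Ti=CH2 may be trapped by the alkyne, or it may methylenate ketone 20 if the Claisen step starts early. The fallback avoids titanium carbenes and sets out from 13.
- Ozonolysis with PPh3 gives formyl acid F3.
- Horner–Wadsworth–Emmons olefination with diethyl (2-methoxyprop-2-enyl)phosphonate and LiN(SiMe3)2 (2.2 equiv) gives diene acid F4.
- Masamune–Brooks chain extension (carbonyldiimidazole, then Mg(O2CCH2CO2CH2C≡CCH3)2) gives but-2-ynyl β-keto ester F5.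
- Heating F5 at 130–150 °C triggers a Carroll rearrangement with loss of CO2. This delivers 20, where the route is rejoined at the second half of step 10.

*Step 13 (oxidation of C3 in the presence of the enol ether).* Peroxidation of the enol ether could compete. The fallback sets out from 23.
- Wet silica with oxalic acid hydrolyses the enol ether to β,γ-unsaturated ketone F6.
- Riley oxidation (SeO2, dioxane, 70 °C) acts at C3, which is both α to the ketone and allylic. It gives the 2,3-dione, which enolises to diosphenol tert-butyl ester F7.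
- CF3CO2H in CH2Cl2 then gives 25 directly, so step 14 falls away.

**Further compounds**
F1 | step 10 | tert-butyl (3R,6R,7S,8S)-8-hydroxy-6-[(1E)-3-methoxybuta-1,3-dienyl]-3,6,7,10-tetramethyldodeca-10,11-dienoate | C=C(OC)/C=C/[C@@](C)(CC[C@@H](C)CC(=O)OC(C)(C)C)[C@H](C)[C@@H](O)CC(C)=C=C
F2 | step 10 | tert-butyl (3R,6R,7S,8S)-8-acetyloxy-6-[(1E)-3-methoxybuta-1,3-dienyl]-3,6,7,10-tetramethyldodeca-10,11-dienoate | C=C(OC)/C=C/[C@@](C)(CC[C@@H](C)CC(=O)OC(C)(C)C)[C@H](C)[C@@H](OC(C)=O)CC(C)=C=C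
F3 | step 9 | (2S,3S,6R)-8-tert-butoxy-3-formyl-2,3,6-trimethyl-8-oxooctanoic acid | O=C[C@@](C)(CC[C@@H](C)CC(=O)OC(C)(C)C)[C@H](C)C(=O)O
F4 | step 9 | (2S,3R,6R)-8-tert-butoxy-3-[(1E)-3-methoxybuta-1,3-dienyl]-2,3,6-trimethyl-8-oxooctanoic acid | C=C(OC)/C=C/[C@@](C)(CC[C@@H](C)CC(=O)OC(C)(C)C)[C@H](C)C(=O)O
F5 | step 9 | 1-(but-2-yn-1-yl) 10-tert-butyl (4S,5R,8R)-5-[(1E)-3-methoxybuta-1,3-dienyl]-4,5,8-trimethyl-3-oxodecanedioate | C=C(OC)/C=C/[C@@](C)(CC[C@@H](C)CC(=O)OC(C)(C)C)[C@H](C)C(=O)CC(=O)OCC#CC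
F6 | step 13 | tert-butyl (3R)-5-[(1R,2S,3S,4aS,8aR)-3-acetyloxy-1,2,4a-trimethyl-5-methylidene-7-oxodecahydronaphthalen-1-yl]-3-methylpentanoate | C=C1CC(=O)C[C@@H]2[C@@](C)(CC[C@@H](C)CC(=O)OC(C)(C)C)[C@H](C)[C@@H](OC(C)=O)C[C@]12C
F7 | step 13 | tert-butyl (3R)-5-[(1R,2S,3S,4aS,8aR)-3-acetyloxy-7-hydroxy-1,2,4a-trimethyl-5-methylidene-6-oxo-1,2,3,4,4a,5,6,8a-octahydronaphthalen-1-yl]-3-methylpentanoate | C=C1C(=O)C(O)=C[C@@H]2[C@@](C)(CC[C@@H](C)CC(=O)OC(C)(C)C)[C@H](C)[C@@H](OC(C)=O)C[C@]12C
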